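## Retrosynthetic overview

1. The 14-membered ring is closed last, at C1–C14, by a SmI2 ketyl-radical addition to a 3-(acetoxymethyl)butenolide; loss of acetate from the resulting Sm enolate gives the exo-methylene. The lactone ring is therefore formed before the macrocycle.
2. The butenolide comes from a γ-hydroxy ynoate (syn-hydroalumination, formaldehyde trap, lactonisation); C2 is set by Zn-ProPhenol addition of methyl propiolate to an enal.
3. C5–C6 and the C6 stereocentre come from a catalytic asymmetric vinylogous Mukaiyama aldol of a C11 enal with a senecioyl morpholine amide dienolate.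
4. The C11 enal comes from a B-alkyl Suzuki coupling of an (E)-vinyl iodide (alkyne carboalumination) with a dienol made from (E)-3-methylpent-2-en-4-yn-1-ol.

Numbering used for the target (cembrane): C1 = ring-fusion CH carrying C15(=CH2)–C16(=O)O; C2 = lactone O–CH; C3=C4(Me); C5; C6(OAc); C7=C8(Me); C9; C10; C11=C12(Me); C13; C14(OH). The target is (1S,2S,6S,14S), all-E, trans-fused lactone.

Assumption: protecting-group atoms (TBS) are not counted toward the eight-atom limit, so the commercial TBS ether of but-3-yn-1-ol is used as a starting material.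

## Route

Step 1
Reactants: 1, tert-butyl(but-3-yn-1-yloxy)dimethylsilane
Product: 2, (E)-tert-butyl[(4-iodo-3-methylbut-3-en-1-yl)oxy]dimethylsilane
Conditions: Me3Al (2.5 equiv), Cp2ZrCl2 (0.25 equiv), CH2Cl2, 0 °C to rt; then I2, THF, −30 to 0 °C
Reagents that add atoms: trimethylaluminium, C[Al](C)C; iodine, II
Why: Negishi Zr-catalysed carboalumination adds Me–Al syn across the terminal alkyne and iodinolysis proceeds with retention, fixing the E C11=C12 alkene.

Step 2
Reactants: 3, (E)-3-methylpent-2-en-4-yn-1-ol
Product: 4, (E)-3-methylpenta-2,4-dien-1-ol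
Conditions: Zn(Cu/Ag), MeOH–H2O (1:1), 45 °C
Reagents that add atoms: none
Why: Boland semireduction of a conjugated enyne stops cleanly at the diene and leaves the existing E alkene (future C7=C8) untouched.

Step 3
Reactants: 4, (E)-3-methylpenta-2,4-dien-1-ol; 2, (E)-vinyl iodide
Product: 5, (2E,6E)-9-[(tert-butyldimethylsilyl)oxy]-3,7-dimethylnona-2,6-dien-1-ol
Conditions: 4, 9-BBN-H (2.2 equiv), THF, 0 °C to rt; then 2, PdCl2(dppf) (5 mol %), AsPh3, aq Cs2CO3, DMF, rt
Reagents that add atoms: none
Why: 9-BBN hydroborates only the terminal vinyl group (anti-Markovnikov; the trisubstituted alkene is inert), and the B-alkyl Suzuki–Miyaura coupling forms C9–C10... more precisely the C10–C11 sp3–sp2 bond with retention of both alkene geometries.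

Step 4
Reactants: 5, C11 allylic alcohol
Product: 6, (2E,6E)-9-[(tert-butyldimethylsilyl)oxy]-3,7-dimethylnona-2,6-dienal
Conditions: MnO2 (20 equiv), CH2Cl2, rt
Reagents that add atoms: none
Why: Chemoselective allylic oxidation gives the enal without E/Z isomerisation or silyl ether cleavage.

Step 5
Reactants: 7, 3-methylbut-2-enoyl chloride; 8, morpholine
Product: 9, 3-methyl-1-(morpholin-4-yl)but-2-en-1-one
Conditions: morpholine (2.1 equiv), CH2Cl2, 0 °C
Reagents that add atoms: none
Why: Simple N-acylation; excess morpholine rather than Et3N avoids vinylketene formation and deconjugation.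

Step 6
Reactants: 9, senecioyl morpholine amide
Product: 10, 4-[(1Z)-1-[(tert-butyldimethylsilyl)oxy]-3-methylbuta-1,3-dien-1-yl]morpholine
Conditions: LDA, THF–DMPU, −78 °C; TBSCl, −78 °C to rt
Reagents that add atoms: tert-butyldimethylsilyl chloride, CC(C)(C)[Si](C)(C)Cl
Why: Kinetic γ-deprotonation of the β,β-dimethyl enamide and O-silylation give the N,O-silyl dienyl ketene acetal used in vinylogous aldol chemistry.

Step 7
Reactants: 6, C11 enal; 10, silyl dienyl ketene N,O-acetal
Product: 11, (2E,5S,6E,10E)-13-[(tert-butyldimethylsilyl)oxy]-5-hydroxy-3,7,11-trimethyl-1-(morpholin-4-yl)trideca-2,6,10-trien-1-one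
Conditions: SiCl4 (1.1 equiv), Denmark binaphthyldiamine bisphosphoramide (5 mol %; the enantiomer giving Si-face attack, expected (S,S), to be confirmed by Mosher analysis), i-Pr2NEt (10 mol %), CH2Cl2, −72 °C; aq KF/NaHCO3
Reagents that add atoms: none
Why: Denmark Lewis-base-activated SiCl4 vinylogous Mukaiyama aldol is γ-selective and E-selective with amide dienolates and enals; catalyst-controlled Si-face addition sets C6 as S and creates the E C3=C4 alkene.

Step 8
Reactants: 11, hydroxy morpholine amide
Product: 12, (2E,5S,6E,10E)-13-[(tert-butyldimethylsilyl)oxy]-5-hydroxy-3,7,11-trimethyltrideca-2,6,10-trienal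
Conditions: DIBAL-H (3 equiv), THF, −78 °C; Rochelle salt
Reagents that add atoms: none
Why: Morpholine amides behave like Weinreb amides, so the stable tetrahedral aluminate releases the enal only on work-up (one equivalent of hydride is consumed by the free OH).

Step 9
Reactants: 12, hydroxy enal; 13, methyl propiolate
Product: 14, methyl (4S,5E,8S,9E,13E)-16-[(tert-butyldimethylsilyl)oxy]-4,8-dihydroxy-6,10,14-trimethylhexadeca-5,9,13-trien-2-ynoate
Conditions: 13 (3 equiv), Me2Zn (4 equiv), ProPhenol (20 mol %; the enantiomer giving Re-face addition, expected (R,R), to be confirmed by Mosher analysis), Ph3P=O (40 mol %), toluene, 4 °C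
Reagents that add atoms: none
Why: Trost Zn-ProPhenol alkynylation is at its best with enals and propiolate; catalyst-controlled Re-face 1,2-addition sets C2 as S (the extra Me2Zn covers the free C6–OH).

Step 10
Reactants: 14, γ-hydroxy ynoate
Product: 15, (5S)-3-(hydroxymethyl)-5-[(1E,4S,5E,9E)-12-[(tert-butyldimethylsilyl)oxy]-4-hydroxy-2,6,10-trimethyldodeca-1,5,9-trien-1-yl]furan-2(5H)-one
Conditions: DIBAL-H (2 equiv), THF, −78 to 0 °C; then i-Bu2AlH·NMO (1.5 equiv), 0 °C; monomeric HCHO in THF, 0 °C to rt; Rochelle salt; PPTS (cat.), CH2Cl2, rt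
Reagents that add atoms: formaldehyde, C=O
Why: Tsuda/Ramachandran syn-hydroalumination of the ynoate puts H on C1 and Al on C15, the α-alanyl acrylate is trapped by formaldehyde with retention, and the resulting Z-γ-hydroxy ester (C2 cis to the ester) lactonises to the 3-(hydroxymethyl)butenolide without touching C2.

Step 11
Reactants: 15, diol butenolide
Product: 16, {(5S)-5-[(1E,4S,5E,9E)-4-acetoxy-12-[(tert-butyldimethylsilyl)oxy]-2,6,10-trimethyldodeca-1,5,9-trien-1-yl]-2-oxo-2,5-dihydrofuran-3-yl}methyl acetate
Conditions: Ac2O (4 equiv), pyridine, CH2Cl2, 0 °C to rt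
Reagents that add atoms: acetic anhydride, CC(=O)OC(C)=O
Why: One acylation installs both the C6 acetate of the target and the allylic acetate leaving group needed in the ring closure; pyridine is too weak a base to epimerise C2.

Step 12
Reactants: 16, bis-acetate silyl ether
Product: 17, {(5S)-5-[(1E,4S,5E,9E)-4-acetoxy-12-hydroxy-2,6,10-trimethyldodeca-1,5,9-trien-1-yl]-2-oxo-2,5-dihydrofuran-3-yl}methyl acetate
Conditions: HF·pyridine, pyridine, THF, 0 °C to rt
Reagents that add atoms: none
Why: Buffered fluoride removes the primary TBS ether without acetate migration, allylic ionisation at C6 or base-induced damage to the butenolide.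

Step 13
Reactants: 17, primary alcohol
Product: 18, {(5S)-5-[(1E,4S,5E,9E)-4-acetoxy-2,6,10-trimethyl-12-oxododeca-1,5,9-trien-1-yl]-2-oxo-2,5-dihydrofuran-3-yl}methyl acetate
Conditions: Dess–Martin periodinane, NaHCO3, CH2Cl2, 0 °C; filtered and used at once
Reagents that add atoms: none
Why: Buffered Dess–Martin oxidation gives the β,γ-unsaturated aldehyde without base-mediated migration of the C11=C12 alkene into conjugation.

Step 14
Reactants: 18, aldehyde acetoxymethylbutenolide
Product: 19, kericembrenolide D
Conditions: SmI2 (2.2 equiv, syringe pump), HMPA (10 equiv), THF, 1 mM in 18, −78 °C; AcOH/THF quench at −78 °C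
Reagents that add atoms: none
Why: Proposed new method: SmI2–HMPA reduces the aldehyde to a non-chelated Sm(III) ketyl radical that adds to the butenolide β-carbon anti to the C2 side chain (setting C1 and the trans ring fusion), with the ring chain antiperiplanar across C14–C1 and the bulky Sm–O group away from C15 (predicting 14S), after which the α-lactone radical is reduced to the Sm enolate and expels acetate to give the exo-methylene; the closest known reactions are SmI2 ketyl–olefin couplings with acrylates and butenolides, radical addition–elimination allylation with Baylis–Hillman acetates, and McMurry/Pattenden radical-type 14-membered cembranoid ring closures.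

## Compound list

1 | tert-butyl(but-3-yn-1-yloxy)dimethylsilane | C#CCCO[Si](C)(C)C(C)(C)C | starting material
2 | (E)-tert-butyl[(4-iodo-3-methylbut-3-en-1-yl)oxy]dimethylsilane | I/C=C(\C)CCO[Si](C)(C)C(C)(C)C | intermediate
3 | (E)-3-methylpent-2-en-4-yn-1-ol | OC/C=C(\C)C#C | starting material
4 | (E)-3-methylpenta-2,4-dien-1-ol | OC/C=C(\C)C=C | intermediate
5 | (2E,6E)-9-[(tert-butyldimethylsilyl)oxy]-3,7-dimethylnona-2,6-dien-1-ol | OC/C=C(\C)CC/C=C(\C)CCO[Si](C)(C)C(C)(C)C | intermediate
6 | (2E,6E)-9-[(tert-butyldimethylsilyl)oxy]-3,7-dimethylnona-2,6-dienal | O=C/C=C(\C)CC/C=C(\C)CCO[Si](C)(C)C(C)(C)C | intermediate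
7 | 3-methylbut-2-enoyl chloride | CC(C)=CC(=O)Cl | starting material
8 | morpholine | C1COCCN1 | starting material
9 | 3-methyl-1-(morpholin-4-yl)but-2-en-1-one | CC(C)=CC(=O)N1CCOCC1 | intermediate
10 | 4-[(1Z)-1-[(tert-butyldimethylsilyl)oxy]-3-methylbuta-1,3-dien-1-yl]morpholine | C=C(C)/C=C(\O[Si](C)(C)C(C)(C)C)N1CCOCC1 | intermediate
11 | (2E,5S,6E,10E)-13-[(tert-butyldimethylsilyl)oxy]-5-hydroxy-3,7,11-trimethyl-1-(morpholin-4-yl)trideca-2,6,10-trien-1-one | O=C(/C=C(\C)C[C@H](O)/C=C(\C)CC/C=C(\C)CCO[Si](C)(C)C(C)(C)C)N1CCOCC1 | intermediate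
12 | (2E,5S,6E,10E)-13-[(tert-butyldimethylsilyl)oxy]-5-hydroxy-3,7,11-trimethyltrideca-2,6,10-trienal | O=C/C=C(\C)C[C@H](O)/C=C(\C)CC/C=C(\C)CCO[Si](C)(C)C(C)(C)C | intermediate
13 | methyl propiolate | C#CC(=O)OC | starting material
14 | methyl (4S,5E,8S,9E,13E)-16-[(tert-butyldimethylsilyl)oxy]-4,8-dihydroxy-6,10,14-trimethylhexadeca-5,9,13-trien-2-ynoate | COC(=O)C#C[C@@H](O)/C=C(\C)C[C@H](O)/C=C(\C)CC/C=C(\C)CCO[Si](C)(C)C(C)(C)C | intermediate
15 | (5S)-3-(hydroxymethyl)-5-[(1E,4S,5E,9E)-12-[(tert-butyldimethylsilyl)oxy]-4-hydroxy-2,6,10-trimethyldodeca-1,5,9-trien-1-yl]furan-2(5H)-one | OCC1=C[C@H](/C=C(\C)C[C@H](O)/C=C(\C)CC/C=C(\C)CCO[Si](C)(C)C(C)(C)C)OC1=O | intermediate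
16 | {(5S)-5-[(1E,4S,5E,9E)-4-acetoxy-12-[(tert-butyldimethylsilyl)oxy]-2,6,10-trimethyldodeca-1,5,9-trien-1-yl]-2-oxo-2,5-dihydrofuran-3-yl}methyl acetate | CC(=O)OCC1=C[C@H](/C=C(\C)C[C@H](OC(C)=O)/C=C(\C)CC/C=C(\C)CCO[Si](C)(C)C(C)(C)C)OC1=O | intermediate
17 | {(5S)-5-[(1E,4S,5E,9E)-4-acetoxy-12-hydroxy-2,6,10-trimethyldodeca-1,5,9-trien-1-yl]-2-oxo-2,5-dihydrofuran-3-yl}methyl acetate | CC(=O)OCC1=C[C@H](/C=C(\C)C[C@H](OC(C)=O)/C=C(\C)CC/C=C(\C)CCO)OC1=O | intermediate
18 | {(5S)-5-[(1E,4S,5E,9E)-4-acetoxy-2,6,10-trimethyl-12-oxododeca-1,5,9-trien-1-yl]-2-oxo-2,5-dihydrofuran-3-yl}methyl acetate | CC(=O)OCC1=C[C@H](/C=C(\C)C[C@H](OC(C)=O)/C=C(\C)CC/C=C(\C)CC=O)OC1=O | intermediate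
19 | kericembrenolide D, (1S,2S,6S,14S; 3E,7E,11E) | C=C1C(=O)O[C@H]2/C=C(\C)C[C@H](OC(C)=O)/C=C(\C)CC/C=C(\C)C[C@H](O)[C@H]12 | target

## Step count and risks

Total steps: 14. Longest linear sequence: 11 (steps 1, 3, 4, 7, 8, 9, 10, 11, 12, 13, 14).

Steps most likely to fail:

1. **Step 14 (SmI2 macrocyclisation).** Risks are pinacol dimerisation or simple reduction instead of ring closure, direct reduction of the allylic acetate, translactonisation onto the new C14 alkoxide, and the wrong C14 epimer. Fallback: change the radical and its oxidation level. Oxidise 17 to the C14 acid, make the phenyl selenoester, and close the same C1–C14 bond by acyl-radical macrocyclisation ((TMS)3SiH/AIBN, high dilution). Then eliminate AcOH with DBU to give the exo-methylene and set C14 by a separate diastereoselective ketone reduction.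

2. **Step 10 (hydroalumination / formaldehyde trap / lactonisation).** Risks are E/Z scrambling of the alanyl acrylate through the allenolate and poor capture of formaldehyde. Fallback: build the same butenolide by cross-coupling. Pd(PPh3)4/Bu3SnH syn-hydrostannation of 14 gives the α-stannyl butenolide; iododestannylation and Stille coupling with Bu3SnCH2OH then install the hydroxymethyl group.

3. **Step 9 (asymmetric alkynylation of a substrate with a free hydroxyl).** Risks are catalyst perturbation by the zinc alkoxide and uncertain sense or level of induction at C2. Fallback: set C2 by reduction instead of addition. Add lithiated methyl propiolate to 12 without stereocontrol, oxidise to the ynone (MnO2), and reduce with a Noyori Ru–TsDPEN transfer hydrogenation or CBS catalyst.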